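**Retrosynthetic overview**

1. Labels: chain C1 (=CH2 of the isopropenyl group), C2, C3 (CHOH), C4, C5, C6 (C=CH2); ring A: C7 (tertiary carbinol), C8, C9, C10 (C–Br), C11 (C–Cl), C12. C3 lies four bonds (C3–C4–C5–C6–C7) from the nearest stereocentre of ring A, so only a chiral reagent can set it and the C2–C3 bond can be made last.
2. Target ⇐ C7 silyl ether ⇐ C2–C3 disconnection: ligand-controlled addition of diisopropenylzinc to the C3 aldehyde of the complete halogenated fragment.
3. C3 aldehyde ⇐ C6 ketone (methylenation, acetal release) ⇐ ring A ester; the C5–C6 bond comes from a Grignard addition to the C6 aldehyde, followed by oxidation.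
4. Ring A halogens ⇐ chloroetherification tethered through the C7 hydroxyl (transient C7–O–C10 bridge, sets C11–Cl), then bromide opening of the bridge at C10 with retention through a chloronium ion.
5. Ring A is formed first, by an auxiliary-controlled Diels–Alder reaction of isoprene with a methylene dioxolanone from (R)-lactic acid (sets C7); the oxa bridge is the only other ring formed (step 5) and is opened again (step 6).

Key step: step 14

Remark on the chemistry: the C7 hydroxyl is carried as a triethylsilyl ether, which should survive the Grignard, titanium and acetal-cleavage steps better than a trimethylsilyl ether and is still removable with buffered HF·pyridine.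

**Route**

Step 1
Reactants: 1 (R)-lactic acid; 2 pivalaldehyde
Product: 3 (2R,5R)-2-tert-butyl-5-methyl-1,3-dioxolan-4-one
Conditions: TsOH·H2O (cat.), H2SO4 (cat.), pentane, reflux, Dean–Stark; recrystallisation from pentane/Et2O at −78 °C
Reagents that add atoms: none
Why: Acid-catalysed acetalisation of the α-hydroxy acid (dioxolanone formation) keeps C5 from lactic acid and sets the acetal carbon C2 under thermodynamic control, the cis (2R,5R) isomer being enriched by crystallisation.

Step 2
Reactants: 3 (2R,5R)-2-tert-butyl-5-methyl-1,3-dioxolan-4-one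
Product: 5 (2R)-2-tert-butyl-5-methylidene-1,3-dioxolan-4-one, via bromodioxolanone 4 (not isolated)
Conditions: NBS, azobisisobutyronitrile (cat.), cyclohexane, reflux; filter; then Et3N, Et2O, 0 °C → rt
Reagents that add atoms: none
Why: Wohl–Ziegler radical bromination at the captodative C5–H followed by E2 dehydrobromination towards the methyl group gives the exocyclic alkene, while the acetal carbon C2 is untouched and now carries all stereochemical information.

Step 3
Reactants: 5 (2R)-2-tert-butyl-5-methylidene-1,3-dioxolan-4-one; 6 isoprene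
Product: 7 (2R,5S)-2-tert-butyl-8-methyl-1,3-dioxaspiro[4.5]dec-7-en-4-one
Conditions: isoprene (excess), 2,6-di-tert-butyl-4-methylphenol (cat.), toluene, sealed tube, 100 °C
Reagents that add atoms: none
Why: A thermal Diels–Alder cycloaddition forms ring A with "para" regiochemistry (larger diene coefficient at the CH2 next to the methyl-bearing carbon, larger dienophile coefficient at its CH2), and the diene adds to the face opposite the tert-butyl group, which sets the spiro carbon (future C7) as S; any meta regioisomer would be removed by chromatography.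

Step 4
Reactants: 7 (2R,5S)-2-tert-butyl-8-methyl-1,3-dioxaspiro[4.5]dec-7-en-4-one
Product: 8 methyl (1S)-1-hydroxy-4-methylcyclohex-3-ene-1-carboxylate
Conditions: NaOMe (0.2 equiv), MeOH, 0 °C → rt
Reagents that add atoms: methanol, CO
Why: Base-catalysed transesterification of the acylal lactone opens the dioxolanone, and the hemiacetal alkoxide expels pivalaldehyde without touching C7.

Step 5
Reactants: 8 methyl (1S)-1-hydroxy-4-methylcyclohex-3-ene-1-carboxylate
Product: 9 methyl (1S,3R,4R)-3-endo-chloro-4-methyl-7-oxabicyclo[2.2.1]heptane-1-carboxylate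
Conditions: trichloroisocyanuric acid (0.37 equiv), MeCN, 0 °C, dark
Reagents that add atoms: trichloroisocyanuric acid, ClN1C(=O)N(Cl)C(=O)N(Cl)C1=O
Why: In this electrophilic chloroetherification (halocyclisation) chlorine adds to the ring alkene on the face opposite the C7 hydroxyl, which attacks the tertiary carbon C10 (Markovnikov) through a boat, so anti addition sets C11–Cl (R) and the C10–O bond (R) relative to C7; the methyl ester is a much poorer internal nucleophile than the hydroxyl.

Step 6
Reactants: 9 methyl (1S,3R,4R)-3-endo-chloro-4-methyl-7-oxabicyclo[2.2.1]heptane-1-carboxylate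
Product: 10 methyl (1S,3R,4R)-4-bromo-3-chloro-1-hydroxy-4-methylcyclohexane-1-carboxylate
Conditions: BBr3 (1.2 equiv), CH2Cl2, −78 → −20 °C; then ice-cold H2O
Reagents that add atoms: boron tribromide, BrB(Br)Br
Why: In this BBr3 ether cleavage boron activates the bridging oxygen, only the C10–O bond can ionise (C7 is α to the ester), the anti chlorine at C11 bridges the developing cation, and bromide opens this chloronium ion at the tertiary carbon anti to chlorine, so C10 should gain bromine with net retention (cis to the C7 oxygen, trans to chlorine).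

Step 7
Reactants: 10 methyl (1S,3R,4R)-4-bromo-3-chloro-1-hydroxy-4-methylcyclohexane-1-carboxylate
Product: 11 methyl (1S,3R,4R)-4-bromo-3-chloro-4-methyl-1-(triethylsilyloxy)cyclohexane-1-carboxylate
Conditions: TESOTf (1.5 equiv), 2,6-lutidine (2.5 equiv), CH2Cl2, −78 → 0 °C
Reagents that add atoms: triethylsilyl trifluoromethanesulfonate, CC[Si](CC)(CC)OS(=O)(=O)C(F)(F)F
Why: Silylation of the hindered tertiary alcohol with a silyl triflate uses a hindered pyridine base that is too weak to eliminate the tertiary bromide.

Step 8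
Reactants: 11 methyl (1S,3R,4R)-4-bromo-3-chloro-4-methyl-1-(triethylsilyloxy)cyclohexane-1-carboxylate
Product: 12 (1S,3R,4R)-4-bromo-3-chloro-4-methyl-1-(triethylsilyloxy)cyclohexane-1-carbaldehyde
Conditions: iBu2AlH (1.2 equiv), CH2Cl2, −78 °C; MeOH, then aq potassium sodium tartrate
Reagents that add atoms: none
Why: Partial reduction of an α-silyloxy ester with iBu2AlH at −78 °C stops at the aldehyde because the chelated tetrahedral aluminium hemiacetal survives until the quench, and the alkyl halides are inert to the hydride at this temperature.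

Step 9
Reactants: 12 (1S,3R,4R)-4-bromo-3-chloro-4-methyl-1-(triethylsilyloxy)cyclohexane-1-carbaldehyde; 13 2-(2-bromoethyl)-1,3-dioxolane
Product: 15 1-[(1S,3R,4R)-4-bromo-3-chloro-4-methyl-1-(triethylsilyloxy)cyclohexyl]-3-(1,3-dioxolan-2-yl)propan-1-ol (both carbinol epimers), via Grignard reagent 14 (not isolated)
Conditions: Mg, THF, 25 °C; then 12, THF, −78 → −40 °C; pH 7 phosphate buffer at −78 °C
Reagents that add atoms: none
Why: Grignard addition to the non-enolisable aldehyde forms the C5–C6 bond at −78 °C, fast enough that the basic reagent should not eliminate the tertiary bromide or move the silyl group; the new carbinol centre is removed in the next step.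

Step 10
Reactants: 15 1-[(1S,3R,4R)-4-bromo-3-chloro-4-methyl-1-(triethylsilyloxy)cyclohexyl]-3-(1,3-dioxolan-2-yl)propan-1-ol
Product: 16 1-[(1S,3R,4R)-4-bromo-3-chloro-4-methyl-1-(triethylsilyloxy)cyclohexyl]-3-(1,3-dioxolan-2-yl)propan-1-one
Conditions: Dess–Martin periodinane (1.5 equiv), pyridine (5 equiv), CH2Cl2, 0 °C → rt
Reagents that add atoms: none
Why: Dess–Martin oxidation of the secondary alcohol runs under buffered, near-neutral conditions that leave the acetal, the silyl ether and both halides untouched.

Step 11
Reactants: 16 1-[(1S,3R,4R)-4-bromo-3-chloro-4-methyl-1-(triethylsilyloxy)cyclohexyl]-3-(1,3-dioxolan-2-yl)propan-1-one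
Product: 17 2-{3-[(1S,3R,4R)-4-bromo-3-chloro-4-methyl-1-(triethylsilyloxy)cyclohexyl]but-3-en-1-yl}-1,3-dioxolane
Conditions: (C5H5)2Ti(CH3)2 (3 equiv), toluene, 70 °C, dark
Reagents that add atoms: bis(cyclopentadienyl)dimethyltitanium (C5H5)2Ti(CH3)2, C[Ti](C)(C1C=CC=C1)C1C=CC=C1
Why: In the Petasis methylenation thermally generated (C5H5)2Ti=CH2 undergoes [2+2] addition to the hindered ketone and cycloreversion to the 1,1-disubstituted alkene without base or strong Lewis acid, so the tertiary bromide, the acetal and the silyl ether should survive.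

Step 12
Reactants: 17 2-{3-[(1S,3R,4R)-4-bromo-3-chloro-4-methyl-1-(triethylsilyloxy)cyclohexyl]but-3-en-1-yl}-1,3-dioxolane
Product: 19 4-[(1S,3R,4R)-4-bromo-3-chloro-4-methyl-1-(triethylsilyloxy)cyclohexyl]pent-4-enal, via collidinium acetal salt 18 (not isolated)
Conditions: TESOTf (2 equiv), 2,4,6-collidine (3 equiv), CH2Cl2, 0 °C; then H2O, 0 °C → rt
Reagents that add atoms: water, O
Why: In this silyl-triflate-mediated acetal cleavage the dioxolane is opened to an oxocarbenium ion that collidine traps as a pyridinium salt, and water then releases the aldehyde without protic acid or heat, so the tertiary silyl ether (which blocks lactol formation) and the tertiary bromide are kept.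

Step 13
Reactants: 20 2-bromopropene (2 equiv per zinc)
Product: 22 diisopropenylzinc (titrated toluene solution), via isopropenylmagnesium bromide 21 (not isolated)
Conditions: Mg, THF, 40 °C; then ZnCl2 (0.5 equiv relative to 21), Et2O, 0 °C → rt; 1,4-dioxane, filtration under argon; solvent exchanged for toluene
Reagents that add atoms: 2-bromopropene (second equivalent), C=C(C)Br; zinc dichloride, Cl[Zn]Cl
Why: Grignard formation from the vinylic bromide and transmetalation of two equivalents of 21 onto one ZnCl2 give the dialkenylzinc, in which both isopropenyl groups come from 20, and dioxane precipitates the magnesium halide so that the reagent is salt-free, as the catalysed addition requires.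

Step 14
Reactants: 19 4-[(1S,3R,4R)-4-bromo-3-chloro-4-methyl-1-(triethylsilyloxy)cyclohexyl]pent-4-enal; 22 diisopropenylzinc
Product: 23 (3R)-6-[(1S,3R,4R)-4-bromo-3-chloro-4-methyl-1-(triethylsilyloxy)cyclohexyl]-2-methylhepta-1,6-dien-3-ol
Conditions: (2S)-3-exo-morpholinoisoborneol (10 mol %), 22 (2 equiv), toluene, −20 → 0 °C; then H2O
Reagents that add atoms: none
Why: The amino alcohol is zincated by 22 to a chiral zinc amino-alkoxide that binds the aldehyde oxygen at zinc and a second molecule of 22 at its alkoxide oxygen, and one isopropenyl group migrates within this bimetallic assembly to form the C2–C3 bond. The closest known reaction type is the β-amino-alcohol-catalysed enantioselective addition of dialkyl- and dialkenylzinc reagents to aldehydes. No ring is closed. The only new stereocentre, C3, is controlled by the ligand alone: the (2S) ligand delivers the zinc-bound group to the Si face of the aldehyde, which corresponds to 3R here because the incoming isopropenyl group outranks the C4 chain, while the ring stereocentres four bonds away exert no bias. The step needs enantiofacial selectivity and chemoselectivity for the aldehyde: salt-free 22 suppresses the uncatalysed background addition, the organozinc leaves the tertiary bromide, the secondary chloride and the silyl ether alone, and the C7 silyl ether prevents lactol formation.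

Step 15
Reactants: 23 (3R)-6-[(1S,3R,4R)-4-bromo-3-chloro-4-methyl-1-(triethylsilyloxy)cyclohexyl]-2-methylhepta-1,6-dien-3-ol
Product: 24 (3R)-6-[(1S,3R,4R)-4-bromo-3-chloro-1-hydroxy-4-methylcyclohexyl]-2-methylhepta-1,6-dien-3-ol
Conditions: HF·pyridine, pyridine, THF, 0 °C → rt
Reagents that add atoms: none
Why: Fluoride-mediated cleavage of the tertiary triethylsilyl ether with buffered HF·pyridine is mild enough for the tertiary bromide, the secondary chloride and both allylic alcohols.

**Compound list**

1 | (R)-lactic acid | C[C@@H](O)C(=O)O | starting material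
2 | pivalaldehyde | CC(C)(C)C=O | starting material
3 | (2R,5R)-2-tert-butyl-5-methyl-1,3-dioxolan-4-one | C[C@H]1O[C@@H](C(C)(C)C)OC1=O | intermediate
4 | (2S,5S)-5-bromo-2-tert-butyl-5-methyl-1,3-dioxolan-4-one (bromine trans to tert-butyl) | C[C@@]1(Br)O[C@@H](C(C)(C)C)OC1=O | intermediate
5 | (2R)-2-tert-butyl-5-methylidene-1,3-dioxolan-4-one | C=C1O[C@@H](C(C)(C)C)OC1=O | intermediate
6 | isoprene | C=CC(C)=C | starting material
7 | (2R,5S)-2-tert-butyl-8-methyl-1,3-dioxaspiro[4.5]dec-7-en-4-one | CC1=CC[C@]2(CC1)O[C@@H](C(C)(C)C)OC2=O | intermediate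
8 | methyl (1S)-1-hydroxy-4-methylcyclohex-3-ene-1-carboxylate | COC(=O)[C@]1(O)CCC(C)=CC1 | intermediate
9 | methyl (1S,3R,4R)-3-endo-chloro-4-methyl-7-oxabicyclo[2.2.1]heptane-1-carboxylate | COC(=O)[C@@]12CC[C@@](C)(O1)[C@H](Cl)C2 | intermediate
10 | methyl (1S,3R,4R)-4-bromo-3-chloro-1-hydroxy-4-methylcyclohexane-1-carboxylate | COC(=O)[C@]1(O)CC[C@@](C)(Br)[C@H](Cl)C1 | intermediate
11 | methyl (1S,3R,4R)-4-bromo-3-chloro-4-methyl-1-(triethylsilyloxy)cyclohexane-1-carboxylate | COC(=O)[C@]1(O[Si](CC)(CC)CC)CC[C@@](C)(Br)[C@H](Cl)C1 | intermediate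
12 | (1S,3R,4R)-4-bromo-3-chloro-4-methyl-1-(triethylsilyloxy)cyclohexane-1-carbaldehyde | O=C[C@]1(O[Si](CC)(CC)CC)CC[C@@](C)(Br)[C@H](Cl)C1 | intermediate
13 | 2-(2-bromoethyl)-1,3-dioxolane | BrCCC1OCCO1 | starting material
14 | [2-(1,3-dioxolan-2-yl)ethyl]magnesium bromide | Br[Mg]CCC1OCCO1 | intermediate
15 | 1-[(1S,3R,4R)-4-bromo-3-chloro-4-methyl-1-(triethylsilyloxy)cyclohexyl]-3-(1,3-dioxolan-2-yl)propan-1-ol (both carbinol epimers) | OC(CCC1OCCO1)[C@]1(O[Si](CC)(CC)CC)CC[C@@](C)(Br)[C@H](Cl)C1 | intermediate
16 | 1-[(1S,3R,4R)-4-bromo-3-chloro-4-methyl-1-(triethylsilyloxy)cyclohexyl]-3-(1,3-dioxolan-2-yl)propan-1-one | O=C(CCC1OCCO1)[C@]1(O[Si](CC)(CC)CC)CC[C@@](C)(Br)[C@H](Cl)C1 | intermediate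
17 | 2-{3-[(1S,3R,4R)-4-bromo-3-chloro-4-methyl-1-(triethylsilyloxy)cyclohexyl]but-3-en-1-yl}-1,3-dioxolane | C=C(CCC1OCCO1)[C@]1(O[Si](CC)(CC)CC)CC[C@@](C)(Br)[C@H](Cl)C1 | intermediate
18 | 1-{4-[(1S,3R,4R)-4-bromo-3-chloro-4-methyl-1-(triethylsilyloxy)cyclohexyl]-1-[2-(triethylsilyloxy)ethoxy]pent-4-en-1-yl}-2,4,6-trimethylpyridin-1-ium trifluoromethanesulfonate (both epimers at the N,O-acetal carbon) | C=C(CCC(OCCO[Si](CC)(CC)CC)[n+]1c(C)cc(C)cc1C)[C@]1(O[Si](CC)(CC)CC)CC[C@@](C)(Br)[C@H](Cl)C1.[O-]S(=O)(=O)C(F)(F)F | intermediate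
19 | 4-[(1S,3R,4R)-4-bromo-3-chloro-4-methyl-1-(triethylsilyloxy)cyclohexyl]pent-4-enal | O=CCCC(=C)[C@]1(O[Si](CC)(CC)CC)CC[C@@](C)(Br)[C@H](Cl)C1 | intermediate
20 | 2-bromopropene | C=C(C)Br | starting material
21 | isopropenylmagnesium bromide | C=C(C)[Mg]Br | intermediate
22 | diisopropenylzinc | C=C(C)[Zn]C(C)=C | intermediate
23 | (3R)-6-[(1S,3R,4R)-4-bromo-3-chloro-4-methyl-1-(triethylsilyloxy)cyclohexyl]-2-methylhepta-1,6-dien-3-ol | C=C(C)[C@H](O)CCC(=C)[C@]1(O[Si](CC)(CC)CC)CC[C@@](C)(Br)[C@H](Cl)C1 | intermediate
24 | (3R)-6-[(1S,3R,4R)-4-bromo-3-chloro-1-hydroxy-4-methylcyclohexyl]-2-methylhepta-1,6-dien-3-ol | C=C(C)[C@H](O)CCC(=C)[C@]1(O)CC[C@@](C)(Br)[C@H](Cl)C1 | target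

**Step count**

Total steps: 15. Longest linear sequence: 14 steps (steps 1–12, 14 and 15; step 13 prepares the zinc reagent in a side branch).

**Steps most likely to fail**

Step 6 (opening of the oxa bridge). The bridging ether may not ionise cleanly: the boron halide may demethylate the ester before the C10–O bond breaks, the C10 cation may lose a proton instead of capturing bromide, or the freed hydroxyl may return to C10 on work-up. The fallback sets out from 9 and replaces Lewis-acid ionisation followed by aqueous release with a silyl-transfer cleavage that caps the oxygen in the same event. Bromotrimethylsilane with catalytic ZnBr2 in CH2Cl2 (0 °C → rt) should give methyl (1S,3R,4R)-4-bromo-3-chloro-4-methyl-1-(trimethylsilyloxy)cyclohexane-1-carboxylate F1 by the same chloronium-guided bromide delivery. Mild acidic methanolysis (citric acid, MeOH, 0 °C) then removes the trimethylsilyl group and comes back to the route at 10.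

Step 14 (key step). Facial selectivity may be poor with an unbranched aliphatic aldehyde, and transfer of the α-branched alkenyl group from zinc may be slow, so that the uncatalysed addition competes. The fallback sets out from 19 and moves stereocontrol from C–C bond formation to a reagent-controlled ketone reduction. Isopropenylmagnesium bromide 21 in THF at −78 °C should give 6-[(1S,3R,4R)-4-bromo-3-chloro-4-methyl-1-(triethylsilyloxy)cyclohexyl]-2-methylhepta-1,6-dien-3-ol as both C3 epimers F2. Dess–Martin oxidation should give the enone 6-[(1S,3R,4R)-4-bromo-3-chloro-4-methyl-1-(triethylsilyloxy)cyclohexyl]-2-methylhepta-1,6-dien-3-one F3. Corey–Bakshi–Shibata reduction with (S)-1-methyl-3,3-diphenyltetrahydro-1H,3H-pyrrolo[1,2-c][1,3,2]oxazaborole and catecholborane in toluene at −78 °C, with the isopropenyl group as the large substituent, should deliver hydride to the face that gives 3R and comes back to the route at 23.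

Step 11 (methylenation). The [2+2] addition at the hindered ketone may be slow, and the tertiary bromide may lose HBr during prolonged heating at 70 °C. The fallback sets out from 16 and uses a two-stage Peterson olefination at low temperature. (Trimethylsilyl)methyllithium with anhydrous CeCl3 in THF at −78 °C should give 2-[(1S,3R,4R)-4-bromo-3-chloro-4-methyl-1-(triethylsilyloxy)cyclohexyl]-4-(1,3-dioxolan-2-yl)-1-(trimethylsilyl)butan-2-ol F4. Acid-promoted anti elimination (camphorsulfonic acid, cat., dry CH2Cl2, 0 °C) then comes back to the route at 17.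

**Further compounds**

F1 | step 6 | methyl (1S,3R,4R)-4-bromo-3-chloro-4-methyl-1-(trimethylsilyloxy)cyclohexane-1-carboxylate | COC(=O)[C@]1(O[Si](C)(C)C)CC[C@@](C)(Br)[C@H](Cl)C1
F2 | step 14 | 6-[(1S,3R,4R)-4-bromo-3-chloro-4-methyl-1-(triethylsilyloxy)cyclohexyl]-2-methylhepta-1,6-dien-3-ol (both C3 epimers) | C=C(C)C(O)CCC(=C)[C@]1(O[Si](CC)(CC)CC)CC[C@@](C)(Br)[C@H](Cl)C1
F3 | step 14 | 6-[(1S,3R,4R)-4-bromo-3-chloro-4-methyl-1-(triethylsilyloxy)cyclohexyl]-2-methylhepta-1,6-dien-3-one | C=C(C)C(=O)CCC(=C)[C@]1(O[Si](CC)(CC)CC)CC[C@@](C)(Br)[C@H](Cl)C1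
F4 | step 11 | 2-[(1S,3R,4R)-4-bromo-3-chloro-4-methyl-1-(triethylsilyloxy)cyclohexyl]-4-(1,3-dioxolan-2-yl)-1-(trimethylsilyl)butan-2-ol (both carbinol epimers) | C[Si](C)(C)CC(O)(CCC1OCCO1)[C@]1(O[Si](CC)(CC)CC)CC[C@@](C)(Br)[C@H](Cl)C1
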